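**Assumptions on the chemistry.** The target is taken exactly as its SMILES is written: the side chain is the (1'E,3'Z,5'S)-3',5'-dimethylhepta-1',3'-dienyl group, with C2' and C5' cis on the trisubstituted olefin. (R)-2-Methylglycidol is taken to be a commercial material.

Numbering: C1 (OCH2), O2, C3 (carries the side chain C1'–C7'), C4, C4a, C5, C6 (ketone), C7 (methyl carbinol), C8 (acetoxy), C8a; ring A is the pyran, ring B the carbocycle.

## Analysis of the target

The target is a 1,7,8,8a-tetrahydro-6H-isochromen-6-one: ring A is a dihydropyran (C1H2–O2–C3=C4) fused through C4a and C8a to ring B (C4a=C5, C6 ketone, C7, C8, C8a). The unit O2–C3=C4–C4a=C5–C6=O is a doubly vinylogous ester, extended at C3 by a (1'E,3'Z)-diene. Ring B carries three contiguous stereocentres: the tertiary carbinol C7 (R), the acetoxy carbon C8 (R) and the ring-fusion methine C8a (R). O7 and O8 are cis, O8 is trans to the C1 methylene, and in open-chain terms the C8 oxygen and the C4a branch on C8a are anti; a fourth, remote centre C5' (S) lies in the side chain. Sensitive points are the C8 acetate (β to the γ-acidic C8a–H of the dienone, so open to vinylogous elimination), the tertiary α-ketol, the acid-labile dienyl enol ether, and the 3'Z olefin, which isomerises through any cation, radical or allyl anion spread over the chain. The difficulty is that every ring carbon that is not a stereocentre is sp2: C7, C8 and C8a must be fixed before the unsaturation is drawn, and the diene must arrive late and stereospecifically. The strategy rests on C3 (an enol ether carbon, hence a masked ketone) and the C6 ketone being the ends of the chain C3–C4–C4a–C5–C6, whose central carbon C4a sits on ring B. With C3=C4 and C4a=C5 taken back to the saturated level this is a 3-(2-oxoalkyl)cyclohexanone, the pattern left by an enol–alkene photocycloaddition followed by retro-aldol opening.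

## Retrosynthetic reasoning

**32 ⇒ 26 + 31.** The C2'–C3' single bond between the two olefins is cut (Stille coupling). Both olefin geometries are then made separately and carried through a stereoretentive sp2–sp2 coupling. An olefination at C1'=C2' with an allylic phosphorus anion was considered and dropped, because such an anion delocalises over C3'=C4' and would erode the Z geometry. This cut also keeps the diene out of every acidic, basic and photochemical step.

**26 ⇒ 25 ⇒ 24 ⇒ 23.** The vinyl iodide goes back to the C1' aldehyde 25 (Takai iodo-olefination), the acetate to the diol 24, and 24 to the acetonide acetal 23. The acid step that removes both the acetonide and the dimethyl acetal is placed here, before the diene exists, so that the Z olefin never meets acid.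

**23 ⇒ 21 ⇒ 19.** The C4a=C5 double bond is taken back to the ketone 21 (Saegusa dehydrogenation; C5 is the only enolisable position of the C6 ketone because C7 is quaternary). The O2–C3 bond of ring A is then cut: 21 is the cyclodehydration product of the C1 alcohol with the C3 ketone of 19. Closing ring A first turns C3 into an enol ether, so only one ketone is left to dehydrogenate.

**19 ⇒ 17 (key).** C4a–C5 and C3–C4 are cut and C3–C5 is re-formed on paper. 19 is the retro-aldol product of a cyclobutanol that arises from the enol of the β-diketone 17 and the vinyl group on C8a. One light-driven step makes both carbon–carbon bonds of the 1,5-diketone and closes ring B, with C7, C8 and C8a already in the tether.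

**17 ⇒ 13 + 14.** The C5–C6 bond is cut: aldol addition of the methyl ketone 14 to the neopentylic aldehyde 13 and oxidation give the β-diketone. 14 brings C3, C5 and the protected C1' aldehyde.

**13 ⇒ 12 ⇒ 11 ⇒ 9 ⇒ 8.** These are functional-group changes. The C6 aldehyde comes from the PMB-protected primary alcohol, the O7/O8 acetonide from the diol freed from its tertiary silyl ether, and the C1 silyl ether from selective protection of the primary alcohol of 8.

**8 ⇒ 7 ⇒ 6 ⇒ 4.** The C8a–C4a bond is cut: the vinyl group enters by SN2 opening of the trans-epoxy alcohol 7 at C8a. The C8 terminus of the epoxide is neopentylic and therefore blocked, so regiochemistry is secure, and inversion at C8a gives the anti relationship of the C8 hydroxyl and the vinyl group. An anti-selective aldol of a but-3-enoate enolate would be shorter, but boron dienolates of such esters tend to give syn adducts. 7 comes from the (E)-allylic alcohol 6 by reagent-controlled Sharpless epoxidation, and 6 from aldehyde 4 by a two-carbon Wittig extension and reduction.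

**4 ⇒ 2 ⇒ 1.** The quaternary C7 is bought: opening 1 at its methylene carbon leaves the C7–O bond untouched and differentiates the two arms (C6 as PMB ether, C8 as the alcohol that becomes the aldehyde).

**31 ⇒ 29 ⇒ 28 ⇒ 27.** The Z-alkenylstannane comes from the Z-iodide 29 (lithium–iodine exchange, retention), made by iodo-ethylidenation of aldehyde 28, the oxidation product of 27.

## Alternatives that were turned down

**Alternative 1:** Disconnection of C7–C8. The precursor A1 carries the complete ring A and side chain, a 2,3-dioxobutylidene group on C4a (C5, C6, C7) and a formyl group (C8) on C8a. In the forward step samarium diiodide (SmI2) reduces the 1,2-dione, and the samarium-bound C7 ketyl adds to the aldehyde through a chelate to give the cis-diol A2, one acetylation from the target.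
- For: it is the most convergent plan; it creates C7, C8 and ring B in a single late step and needs almost no protecting groups. On step count it is clearly stronger than the chosen route.
- Against: A1 is a cross-conjugated trienyl dione aldehyde with an epimerisable C8a–H that is both α to the aldehyde and γ to the dienone. Under SmI2 the aldehyde is reduced faster than a ketone, the dione goes to the enediolate, and the extended enone and the 3'Z diene can accept electrons. Two new stereocentres would have to be set relative to C8a by chelation alone.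
- Comparison: the chosen route fixes C7, C8 and C8a by reagent control before ring formation, and its risky step runs on a saturated, fully protected substrate without the diene.

**Alternative 2:** Disconnection of C4a–C8a. The precursor A3 is a secondary C8a iodide tethered through C8, C7 and C6 to an ynone (C6(=O)–C5≡C4a) that already carries the C4–C3 arm and the diene; the C7/C8 diol would come from the carbohydrate chiral pool. In the forward step (Me3Si)3SiH with AIBN makes the C8a radical, which adds to C4a (6-endo-dig, polarity-matched β-attack), and hydrogen transfer to the vinyl radical gives enone A4.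
- For: it delivers C4a=C5 directly, so no dehydrogenation is needed; it is thermal and scalable; and C7/C8 are bought. On these points it is stronger.
- Against: C8a is created in the radical step from a planar radical instead of being set beforehand. 5-exo attack at C5 competes. The 3'Z diene sits in a silyl-radical chain, where reversible radical addition scrambles geometry and hydrosilylation can occur. C3 arrives as a silyl-protected carbinol whose stereocentre must be made and later oxidised away before ring A can close.
- Comparison: the chosen route brings C3 in at the ketone level, sets C8a by an SN2 reaction, and keeps the diene out of the ring-forming step, at the price of one dehydrogenation.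

**Alternative 3:** Disconnection of C5–C6. The precursor A5 is ring A with an exocyclic methylene (C5) on C4a, a cross-conjugated dienol ether, and on C8a the dioxolane whose C7 carries the C6 dimethylamide. In the forward step Tf2O with 2-chloropyridine activates the amide, C5 attacks the iminium carbon, and loss of H5 and hydrolysis give the dienone A6.
- For: it is a polar closure that builds ring B and the complete chromophore at once, with no photochemistry and no dehydrogenation. On directness to the dienone it is stronger.
- Against: the amide carbon is flanked by the quaternary C7, whose acetal oxygen can attack the activated amide. Tf2O and traces of triflic acid meet a dienyl enol ether and the Z triene. Protonation would move the exocyclic olefin into the ring (C4a=C8a), erasing the C8a stereocentre. A5 itself is hard to make and store, and the end still needs acid deprotection of the acetonide with the Z diene in place.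
- Comparison: the chosen route forms ring B without acid or electrophile and removes the acetonide before the diene is attached.

Key step: step 14

## Steps

Step 1
Reactants: 1 (R)-2-methylglycidol
Product: 2 (R)-3-[(4-methoxybenzyl)oxy]-2-methylpropane-1,2-diol
Conditions: 4-MeOC6H4CH2OH (5 equiv), NaH (0.2 equiv), 70 °C
Reagents that add atoms: 4-methoxybenzyl alcohol, COc1ccc(CO)cc1
Why: Base-catalysed SN2 opening of the epoxide at its unsubstituted carbon by the benzylic alkoxide; the C7–O bond is not touched, so C7 keeps its configuration, and the Payne rearrangement of 1 is degenerate and cannot racemise it.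

Step 2
Reactants: 2 diol
Product: 3 (S)-1-[(4-methoxybenzyl)oxy]-2-methyl-2,3-bis[(trimethylsilyl)oxy]propane
Conditions: TMSOTf (2.4 equiv), Et3N, CH2Cl2, −78 → 0 °C
Reagents that add atoms: trimethylsilyl trifluoromethanesulfonate, C[Si](C)(C)OS(=O)(=O)C(F)(F)F
Why: Exhaustive silylation; the silyl triflate also reaches the tertiary C7 hydroxyl, which must be masked before the epoxide chemistry of steps 6 and 7.

Step 3
Reactants: 3 bis-silyl ether
Product: 4 (S)-3-[(4-methoxybenzyl)oxy]-2-methyl-2-[(trimethylsilyl)oxy]propanal
Conditions: (COCl)2, DMSO, CH2Cl2, −78 → −30 °C; Et3N, −78 °C → rt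
Reagents that add atoms: none
Why: Swern oxidation applied directly to the primary trimethylsilyl ether: the chlorosulfonium salt exchanges with the unhindered primary O–Si bond and the alkoxysulfonium ylide collapses to the aldehyde, while the tertiary silyl ether has no carbinol hydrogen and stays. C7 is quaternary, so the aldehyde cannot epimerise.

Step 4
Reactants: 4 aldehyde
Product: 5 ethyl (R,E)-5-[(4-methoxybenzyl)oxy]-4-methyl-4-[(trimethylsilyl)oxy]pent-2-enoate
Conditions: Ph3P=CHCO2Et, PhMe, 80 °C
Reagents that add atoms: ethyl (triphenylphosphoranylidene)acetate, CCOC(=O)C=P(c1ccccc1)(c1ccccc1)c1ccccc1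
Why: Wittig reaction of a stabilised ylide with a non-enolisable aldehyde; the E olefin (C8=C8a, with C1 as the ester) is expected.

Step 5
Reactants: 5 enoate
Product: 6 (R,E)-5-[(4-methoxybenzyl)oxy]-4-methyl-4-[(trimethylsilyl)oxy]pent-2-en-1-ol
Conditions: DIBAL-H (2.3 equiv), CH2Cl2, −78 °C; Rochelle salt
Reagents that add atoms: none
Why: 1,2-Reduction of the enoate to the allylic alcohol; silyl and PMB ethers are inert to the hydride.

Step 6
Reactants: 6 allylic alcohol
Product: 7 {(2S,3R)-3-[(S)-1-[(4-methoxybenzyl)oxy]-2-[(trimethylsilyl)oxy]propan-2-yl]oxiran-2-yl}methanol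
Conditions: Ti(OiPr)4 (10 mol %), L-(+)-diethyl tartrate [(2R,3R), 12 mol %], t-BuOOH, 4 Å MS, CH2Cl2, −20 °C
Reagents that add atoms: tert-butyl hydroperoxide, CC(C)(C)OO
Why: Sharpless asymmetric epoxidation of an (E)-allylic alcohol; the tartrate that turns (E)-3-alkylprop-2-en-1-ols into the (2S,3S)-type epoxy alcohols delivers oxygen to the face that sets C8 (R in the later numbering), under reagent control over the remote quaternary C7.

Step 7
Reactants: 7 epoxy alcohol
Product: 8 (2R,3R,4S)-2-ethenyl-5-[(4-methoxybenzyl)oxy]-4-methyl-4-[(trimethylsilyl)oxy]pentane-1,3-diol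
Conditions: CH2=CHMgBr (5 equiv), CuI (20 mol %), THF, −30 → 0 °C
Reagents that add atoms: vinylmagnesium bromide, C=C[Mg]Br
Why: Copper-catalysed Grignard opening of a 2,3-epoxy alcohol; the C8 terminus is neopentylic, so the vinyl group attacks C8a by SN2 with inversion, placing the C8 hydroxyl and the vinyl group anti (C8a R) while C8 keeps the configuration from step 6.

Step 8
Reactants: 8 diol
Product: 9 (2R,3R,4S)-1-[(tert-butyldimethylsilyl)oxy]-2-ethenyl-5-[(4-methoxybenzyl)oxy]-4-methyl-4-[(trimethylsilyl)oxy]pentan-3-ol
Conditions: TBSCl (1.1 equiv), imidazole, CH2Cl2, 0 °C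
Reagents that add atoms: tert-butyldimethylsilyl chloride, CC(C)(C)[Si](C)(C)Cl
Why: Selective silylation of the primary C1 hydroxyl; the C8 hydroxyl is secondary and flanked by the quaternary C7.

Step 9
Reactants: 9 silyl ether
Product: 11 tert-butyl{[(2R)-2-{(4R,5S)-5-[(4-methoxybenzyloxy)methyl]-2,2,5-trimethyl-1,3-dioxolan-4-yl}but-3-en-1-yl]oxy}dimethylsilane, via C7/C8 diol 10 (not isolated)
Conditions: PPTS (0.2 equiv), MeOH–CH2Cl2, rt; then Me2C(OMe)2 (excess), rt
Reagents that add atoms: 2,2-dimethoxypropane, COC(C)(C)OC
Why: The tertiary trimethylsilyl ether is methanolysed by the mild acid far faster than the primary TBS ether; the freed C7/C8 diol is the only 1,2-diol and is closed to the dioxolane by acetal exchange, with no stereocentre touched.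

Step 10
Reactants: 11 PMB ether
Product: 12 [(4S,5R)-5-{(2R)-1-[(tert-butyldimethylsilyl)oxy]but-3-en-2-yl}-2,2,4-trimethyl-1,3-dioxolan-4-yl]methanol
Conditions: DDQ (1.3 equiv), CH2Cl2–pH 7 buffer 10:1, 0 °C → rt
Reagents that add atoms: none
Why: Oxidative cleavage of the 4-methoxybenzyl ether through its benzylic cation; the terminal alkene, acetonide and silyl ether are not oxidised by DDQ under buffered conditions.

Step 11
Reactants: 12 alcohol
Product: 13 (4R,5R)-5-{(2R)-1-[(tert-butyldimethylsilyl)oxy]but-3-en-2-yl}-2,2,4-trimethyl-1,3-dioxolane-4-carbaldehyde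
Conditions: Dess–Martin periodinane, NaHCO3, CH2Cl2, 0 °C → rt
Reagents that add atoms: none
Why: Dess–Martin oxidation of a neopentylic primary alcohol to the C6 aldehyde, which has no α-hydrogen and cannot epimerise.

Step 12
Reactants: 13 aldehyde; 14 1,1-dimethoxypropan-2-one (pyruvaldehyde dimethyl acetal)
Product: 16 1-{(4S,5R)-5-[(2R)-1-{[tert-butyl(dimethyl)silyl]oxy}but-3-en-2-yl]-2,2,4-trimethyl-1,3-dioxolan-4-yl}-1-hydroxy-4,4-dimethoxybutan-3-one (both C6 epimers), via lithium enolate 15 (not isolated)
Conditions: 14, LDA, THF, −78 °C; then 13, −78 °C; NH4Cl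
Reagents that add atoms: none
Why: Kinetic deprotonation of 14 at its methyl group and aldol addition of the lithium enolate to the non-enolisable aldehyde form the C5–C6 bond; the new carbinol centre is oxidised in the next step, so its configuration is irrelevant.

Step 13
Reactants: 16 β-hydroxy ketone
Product: 17 1-{(4R,5R)-5-[(2R)-1-{[tert-butyl(dimethyl)silyl]oxy}but-3-en-2-yl]-2,2,4-trimethyl-1,3-dioxolan-4-yl}-4,4-dimethoxybutane-1,3-dione (β-diketone with the vinyl group on C8a; exists largely as the chelated enol)
Conditions: Dess–Martin periodinane, NaHCO3, CH2Cl2, rt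
Reagents that add atoms: none
Why: Dess–Martin oxidation of a β-hydroxy ketone to the β-diketone under near-neutral conditions, which avoids retro-aldol and retro-Claisen cleavage.

Step 14
Reactants: 17 β-diketone
Product: 19 (3aR,6S,7R,7aR)-7-({[tert-butyl(dimethyl)silyl]oxy}methyl)-6-(3,3-dimethoxy-2-oxopropyl)-2,2,3a-trimethylhexahydro-1,3-benzodioxol-4-one (ring B 1,5-diketone), via cyclobutanol photoadduct 18 (not isolated)
Conditions: hν (300 nm lamps, Pyrex), degassed cyclohexane (5 mM), rt
Reagents that add atoms: none
Why: Intramolecular de Mayo reaction: light near 300 nm is absorbed by the chelated enol of 17, and after intersystem crossing the enone-like triplet bonds through its central carbon C5 to the internal vinyl carbon C4a, closing ring B in the 6-exo-trig mode (the straight mode of a 1,7-diene); the 1,4-biradical (hydroxy-stabilised at C3, primary at C4) then closes the four-membered ring of the cis-fused bicyclo[4.2.0]octanone 18. 18 is a strained β-hydroxy ketone and opens by retro-aldol cleavage of C3–C5, so C3 returns as a ketone and C5 as the α-methylene of the C6 ketone in 19. The closest known reaction type is the enol–alkene [2+2] photocycloaddition of β-diketones with retro-aldol opening, in its intramolecular form with the alkene held on the acyl chain. The one new stereocentre kept in 19, C4a, is set in the first bond formation: a chair-like six-membered arrangement anchored by the cis-dioxolane on C7/C8 puts the alkene terminus C4 and the C1 silyloxymethyl group both equatorial, hence trans; this centre is erased in step 16, so a mixture would converge. The selectivity that matters is reaction through the C3=C5 enol bond and not through C5=C6: both closures open to the C6 end (a five-membered ring by C6–C4a, or the bridged C6–C4 mode) must build a bond to a carbon flanked by the quaternary C7 inside the dioxolane, whereas C5 is an unhindered methine. High dilution suppresses dimerisation, and at 300 nm the enol absorbs far more strongly than the saturated ketones of 19, which limits secondary photochemistry.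

Step 15
Reactants: 19 1,5-diketone
Product: 21 (4aR,7R,8R,8aR)-3-(dimethoxymethyl)-7,8-(isopropylidenedioxy)-7-methyl-4a,5,8,8a-tetrahydro-1H-isochromen-6(7H)-one, via hemiketal 20 (not isolated)
Conditions: HF·pyridine, pyridine, THF, 0 °C → rt; then PPTS (0.2 equiv), PhMe, 4 Å MS, 90 °C
Reagents that add atoms: none
Why: Fluoride removes the primary silyl ether; the C1 hydroxyl adds to the electrophilic C3 ketone (six-membered hemiketal, favoured over the bridged hemiketal at C6), and acid-catalysed loss of water through the C3 oxocarbenium ion gives the C3=C4 enol ether, closing ring A. The acetonide and dimethyl acetal survive the anhydrous weak acid.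

Step 16
Reactants: 21 enol ether ketone
Product: 23 (7R,8R,8aR)-3-(dimethoxymethyl)-7,8-(isopropylidenedioxy)-7-methyl-8,8a-dihydro-1H-isochromen-6(7H)-one, via trimethylsilyl enol ether 22 (not isolated)
Conditions: LDA, TMSCl, THF, −78 °C; then Pd(OAc)2 (1.1 equiv), MeCN, rt
Reagents that add atoms: none
Why: Saegusa–Ito dehydrogenation: C5 is the only enolisable position of the C6 ketone (C7 is quaternary), and the palladium enolate loses the C4a hydrogen by β-hydride elimination to give C4a=C5 in conjugation with the enol ether. The C4a stereocentre disappears; C7, C8 and C8a are not acidic in 21 and are untouched.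

Step 17
Reactants: 23 acetonide acetal
Product: 24 (7R,8R,8aR)-7,8-dihydroxy-7-methyl-6-oxo-6,7,8,8a-tetrahydro-1H-isochromene-3-carbaldehyde
Conditions: TFA–H2O–CH2Cl2 (5:1:10), 0 °C → rt
Reagents that add atoms: water, O
Why: Aqueous acid hydrolysis of the dimethyl acetal and of the isopropylidene acetal; the push–pull dienone is protonated reversibly on oxygen and is the thermodynamic form of ring A. The step is placed before the diene is attached so that the Z olefin never meets acid.

Step 18
Reactants: 24 diol aldehyde
Product: 25 (7R,8R,8aR)-3-formyl-7-hydroxy-7-methyl-6-oxo-6,7,8,8a-tetrahydro-1H-isochromen-8-yl acetate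
Conditions: Ac2O (1.5 equiv), pyridine, DMAP (5 mol %), CH2Cl2, 0 °C
Reagents that add atoms: acetic anhydride, CC(=O)OC(C)=O
Why: Acetylation of the secondary C8 hydroxyl; the tertiary C7 α-ketol hydroxyl is not acylated under these conditions, and the cold, weakly basic medium avoids elimination across C8–C8a.

Step 19
Reactants: 25 acetoxy aldehyde
Product: 26 (7R,8R,8aR)-7-hydroxy-3-[(E)-2-iodoethenyl]-7-methyl-6-oxo-6,7,8,8a-tetrahydro-1H-isochromen-8-yl acetate
Conditions: CrCl2 (8 equiv), CHI3 (3 equiv), THF–dioxane 1:6, 0 °C → rt, dark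
Reagents that add atoms: iodoform, IC(I)I
Why: Takai iodo-olefination; the geminal dichromium reagent is selective for aldehydes over the vinylogous ester carbonyl and the acetate, and gives the E vinyl iodide (C1'=C2').

Step 20
Reactants: 27 (S)-2-methylbutan-1-ol
Product: 28 (S)-2-methylbutanal
Conditions: TEMPO (1 mol %), KBr, NaOCl, NaHCO3, CH2Cl2–H2O, 0 °C
Reagents that add atoms: none
Why: Anelli oxidation under buffered biphasic conditions, known to keep α-branched aldehydes configurationally intact; the solution is used directly.

Step 21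
Reactants: 28 aldehyde
Product: 29 (S,Z)-2-iodo-4-methylhex-2-ene
Conditions: EtPPh3I, n-BuLi, THF, rt; I2, −78 °C; NaHMDS, −20 °C; then 28, −78 °C → rt
Reagents that add atoms: ethyltriphenylphosphonium iodide, CC[P+](c1ccccc1)(c1ccccc1)c1ccccc1.[I-]; iodine, II
Why: Stork–Zhao-type Wittig olefination with the α-iodoethylidene ylide; the unstabilised ylide gives the Z iodoalkene (iodine cis to C5'), which fixes the 3'Z geometry.

Step 22
Reactants: 29 alkenyl iodide
Product: 31 (S,Z)-tributyl(4-methylhex-2-en-2-yl)stannane, via alkenyllithium 30 (not isolated)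
Conditions: t-BuLi (2.1 equiv), Et2O, −78 °C; then Bu3SnCl, −78 °C → rt
Reagents that add atoms: tributyltin chloride, CCCC[Sn](CCCC)(CCCC)Cl
Why: Lithium–iodine exchange and stannylation both proceed with retention of olefin geometry at low temperature; the allylic stereocentre is not acidic enough to be touched.

Step 23
Reactants: 26 vinyl iodide; 31 alkenylstannane
Product: 32 (7R,8R,8aR)-3-[(1E,3Z,5S)-3,5-dimethylhepta-1,3-dien-1-yl]-7-hydroxy-7-methyl-6-oxo-6,7,8,8a-tetrahydro-1H-isochromen-8-yl acetate (target)
Conditions: Pd2(dba)3·CHCl3 (5 mol %), AsPh3 (20 mol %), CuI (10 mol %), DMF, rt, dark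
Reagents that add atoms: none
Why: Stille coupling forms the C2'–C3' bond with retention at both olefins under neutral conditions that tolerate the acetate, the free tertiary alcohol and the dienone; the arsine ligand and CuI co-catalyst speed transmetalation of the α-methyl alkenylstannane.

## Compound list

1 | (R)-2-methylglycidol | OC[C@]1(C)CO1 | starting material
2 | (R)-3-[(4-methoxybenzyl)oxy]-2-methylpropane-1,2-diol | OC[C@](O)(C)COCc1ccc(OC)cc1 | intermediate
3 | (S)-1-[(4-methoxybenzyl)oxy]-2-methyl-2,3-bis[(trimethylsilyl)oxy]propane | C[Si](C)(C)OC[C@](O[Si](C)(C)C)(C)COCc1ccc(OC)cc1 | intermediate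
4 | (S)-3-[(4-methoxybenzyl)oxy]-2-methyl-2-[(trimethylsilyl)oxy]propanal | O=C[C@](O[Si](C)(C)C)(C)COCc1ccc(OC)cc1 | intermediate
5 | ethyl (R,E)-5-[(4-methoxybenzyl)oxy]-4-methyl-4-[(trimethylsilyl)oxy]pent-2-enoate | CCOC(=O)/C=C/[C@](O[Si](C)(C)C)(C)COCc1ccc(OC)cc1 | intermediate
6 | (R,E)-5-[(4-methoxybenzyl)oxy]-4-methyl-4-[(trimethylsilyl)oxy]pent-2-en-1-ol | OC/C=C/[C@](O[Si](C)(C)C)(C)COCc1ccc(OC)cc1 | intermediate
7 | {(2S,3R)-3-[(S)-1-[(4-methoxybenzyl)oxy]-2-[(trimethylsilyl)oxy]propan-2-yl]oxiran-2-yl}methanol | OC[C@@H]1O[C@H]1[C@@](C)(O[Si](C)(C)C)COCc1ccc(OC)cc1 | intermediate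
8 | (2R,3R,4S)-2-ethenyl-5-[(4-methoxybenzyl)oxy]-4-methyl-4-[(trimethylsilyl)oxy]pentane-1,3-diol | OC[C@@H](C=C)[C@@H](O)[C@@](C)(O[Si](C)(C)C)COCc1ccc(OC)cc1 | intermediate
9 | (2R,3R,4S)-1-[(tert-butyldimethylsilyl)oxy]-2-ethenyl-5-[(4-methoxybenzyl)oxy]-4-methyl-4-[(trimethylsilyl)oxy]pentan-3-ol | CC(C)(C)[Si](C)(C)OC[C@@H](C=C)[C@@H](O)[C@@](C)(O[Si](C)(C)C)COCc1ccc(OC)cc1 | intermediate
10 | (2R,3R,4S)-1-[(tert-butyldimethylsilyl)oxy]-2-ethenyl-5-[(4-methoxybenzyl)oxy]-4-methylpentane-3,4-diol | CC(C)(C)[Si](C)(C)OC[C@@H](C=C)[C@@H](O)[C@@](C)(O)COCc1ccc(OC)cc1 | intermediate (not isolated)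
11 | tert-butyl{[(2R)-2-{(4R,5S)-5-[(4-methoxybenzyloxy)methyl]-2,2,5-trimethyl-1,3-dioxolan-4-yl}but-3-en-1-yl]oxy}dimethylsilane | COc1ccc(COC[C@]2(C)OC(C)(C)O[C@@H]2[C@H](C=C)CO[Si](C)(C)C(C)(C)C)cc1 | intermediate
12 | [(4S,5R)-5-{(2R)-1-[(tert-butyldimethylsilyl)oxy]but-3-en-2-yl}-2,2,4-trimethyl-1,3-dioxolan-4-yl]methanol | OC[C@]1(C)OC(C)(C)O[C@@H]1[C@H](C=C)CO[Si](C)(C)C(C)(C)C | intermediate
13 | (4R,5R)-5-{(2R)-1-[(tert-butyldimethylsilyl)oxy]but-3-en-2-yl}-2,2,4-trimethyl-1,3-dioxolane-4-carbaldehyde | O=C[C@]1(C)OC(C)(C)O[C@@H]1[C@H](C=C)CO[Si](C)(C)C(C)(C)C | intermediate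
14 | 1,1-dimethoxypropan-2-one (pyruvaldehyde dimethyl acetal) | COC(OC)C(C)=O | starting material
15 | lithium 3,3-dimethoxyprop-1-en-2-olate (enolate of 14) | C=C(O[Li])C(OC)OC | intermediate (not isolated)
16 | 1-{(4S,5R)-5-[(2R)-1-{[tert-butyl(dimethyl)silyl]oxy}but-3-en-2-yl]-2,2,4-trimethyl-1,3-dioxolan-4-yl}-1-hydroxy-4,4-dimethoxybutan-3-one, both C6 epimers (carbinol centre left undefined) | COC(OC)C(=O)CC(O)[C@]1(C)OC(C)(C)O[C@@H]1[C@H](C=C)CO[Si](C)(C)C(C)(C)C | intermediate
17 | 1-{(4R,5R)-5-[(2R)-1-{[tert-butyl(dimethyl)silyl]oxy}but-3-en-2-yl]-2,2,4-trimethyl-1,3-dioxolan-4-yl}-4,4-dimethoxybutane-1,3-dione | COC(OC)C(=O)CC(=O)[C@]1(C)OC(C)(C)O[C@@H]1[C@H](C=C)CO[Si](C)(C)C(C)(C)C | intermediate (key-step precursor)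
18 | cis-fused bicyclo[4.2.0]octanone cyclobutanol: C3 (hydroxyl, dimethoxymethyl) bonded to C4 and C5; C5 and C4a are the ring fusion; C3 epimers not defined | COC(OC)C1(O)C[C@H]2[C@H](CO[Si](C)(C)C(C)(C)C)[C@H]3OC(C)(C)O[C@@]3(C)C(=O)[C@@H]12 | intermediate (not isolated)
19 | (3aR,6S,7R,7aR)-7-({[tert-butyl(dimethyl)silyl]oxy}methyl)-6-(3,3-dimethoxy-2-oxopropyl)-2,2,3a-trimethylhexahydro-1,3-benzodioxol-4-one | COC(OC)C(=O)C[C@@H]1CC(=O)[C@]2(C)OC(C)(C)O[C@@H]2[C@H]1CO[Si](C)(C)C(C)(C)C | intermediate (key-step product)
20 | C3 hemiketal of the desilylated diketone: 3-(dimethoxymethyl)-3-hydroxy-7,8-(isopropylidenedioxy)-7-methyloctahydro-1H-isochromen-6-one, C3 anomers not defined | COC(OC)C1(O)C[C@@H]2CC(=O)[C@]3(C)OC(C)(C)O[C@@H]3[C@H]2CO1 | intermediate (not isolated)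
21 | (4aR,7R,8R,8aR)-3-(dimethoxymethyl)-7,8-(isopropylidenedioxy)-7-methyl-4a,5,8,8a-tetrahydro-1H-isochromen-6(7H)-one | COC(OC)C1=C[C@@H]2CC(=O)[C@]3(C)OC(C)(C)O[C@@H]3[C@H]2CO1 | intermediate
22 | C5=C6 trimethylsilyl enol ether of 21 | COC(OC)C1=C[C@@H]2C=C(O[Si](C)(C)C)[C@]3(C)OC(C)(C)O[C@@H]3[C@H]2CO1 | intermediate (not isolated)
23 | (7R,8R,8aR)-3-(dimethoxymethyl)-7,8-(isopropylidenedioxy)-7-methyl-8,8a-dihydro-1H-isochromen-6(7H)-one | COC(OC)C1=CC2=CC(=O)[C@]3(C)OC(C)(C)O[C@@H]3[C@H]2CO1 | intermediate
24 | (7R,8R,8aR)-7,8-dihydroxy-7-methyl-6-oxo-6,7,8,8a-tetrahydro-1H-isochromene-3-carbaldehyde | O=CC1=CC2=CC(=O)[C@](C)(O)[C@H](O)[C@H]2CO1 | intermediate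
25 | (7R,8R,8aR)-3-formyl-7-hydroxy-7-methyl-6-oxo-6,7,8,8a-tetrahydro-1H-isochromen-8-yl acetate | O=CC1=CC2=CC(=O)[C@](C)(O)[C@H](OC(C)=O)[C@H]2CO1 | intermediate
26 | (7R,8R,8aR)-7-hydroxy-3-[(E)-2-iodoethenyl]-7-methyl-6-oxo-6,7,8,8a-tetrahydro-1H-isochromen-8-yl acetate | I/C=C/C1=CC2=CC(=O)[C@](C)(O)[C@H](OC(C)=O)[C@H]2CO1 | intermediate
27 | (S)-2-methylbutan-1-ol | CC[C@H](C)CO | starting material
28 | (S)-2-methylbutanal | CC[C@H](C)C=O | intermediate
29 | (S,Z)-2-iodo-4-methylhex-2-ene | CC[C@H](C)/C=C(C)\I | intermediate
30 | (S)-(4-methylhex-2-en-2-yl)lithium, lithium cis to C4 (formally E because lithium ranks below methyl) | CC[C@H](C)/C=C(C)\[Li] | intermediate (not isolated)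
31 | (S,Z)-tributyl(4-methylhex-2-en-2-yl)stannane | CC[C@H](C)/C=C(C)\[Sn](CCCC)(CCCC)CCCC | intermediate
32 | (7R,8R,8aR)-3-[(1E,3Z,5S)-3,5-dimethylhepta-1,3-dien-1-yl]-7-hydroxy-7-methyl-6-oxo-6,7,8,8a-tetrahydro-1H-isochromen-8-yl acetate | CC[C@H](C)/C=C(C)\C=C\C1=CC2=CC(=O)[C@](C)(O)[C@H](OC(C)=O)[C@H]2CO1 | target

## Step count and least certain steps

Total: 23 steps. Longest linear sequence: 20 steps (steps 1–19 and 23); the side-chain branch is steps 20–22.

**Step 14 (key step).** The cycloaddition may run through the C5=C6 enol bond, giving the cyclopentanone or the bridged isomer. The product may also be consumed by secondary photochemistry (α-cleavage next to the α-oxygenated ketones, γ-hydrogen abstraction from the acetal methoxy groups), or the excited enol may abstract the allylic C8a hydrogen. Fallback: starting from 17, the less hindered enol oxygen is acetylated (Ac2O, Et3N, DMAP) to the C3 enol acetate F1. This locks the C3=C5 double bond as the only enone-type chromophore and stops tautomer exchange. Irradiation of F1 should give the cyclobutyl acetate F2, which is photostable as a β-acetoxy ketone. Methanolysis (K2CO3, MeOH) then frees the cyclobutanol and triggers the retro-aldol, returning to the route at 19.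

**Step 15.** Ionisation of the hemiketal at C3 is slowed by the neighbouring acetal carbon, so dehydration may stall, or the dimethyl acetal may ionise first and exchange. Fallback: starting from 20, the hemiketal hydroxyl is silylated under kinetic conditions (TMS-imidazole, or TMSOTf with 2,6-lutidine at −78 °C) to the C3 silyl ketal F3. Enolisation of the only remaining ketone (LDA, TMSCl) gives the silyl enol ether F4, and Pd(OAc)2 dehydrogenates it to the enone F5. In F5 the C4 hydrogens are vinylogously acidic, so DBU expels trimethylsilanol from C3 by an E1cB path that needs no oxocarbenium ion. This returns to the route at 23.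

**Step 7.** Attack at C8a may be slowed by the adjacent quaternary centre, letting bromide opening or epoxide migration compete. Fallback: starting from 4, allylboration with the (Z)-γ-(silyloxymethyl)allylboronate F6 (made from commercial (Z)-but-2-ene-1,4-diol) is used, with a chiral phosphoric acid catalyst to control the aldehyde face. The Z reagent reacts through a chair transition state to give the syn homoallylic alcohol, which is 9 itself, so the route is rejoined at 9 and steps 4–8 are bypassed. Facial control next to the quaternary C7 is the open point of this fallback.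

**Step 17.** Under acid strong enough to open the acetonide, the dienone may lose water across C8–C8a through its dienol, or the free aldehyde diol may degrade. Fallback: starting from 23, the two cleavages are separated and reordered. Acetal exchange in wet acetone over an acidic resin frees only the aldehyde and leaves the acetonide (acetonide aldehyde F7). Takai olefination gives the acetonide vinyl iodide F8. The acetonide is then cleaved on this less sensitive compound (aqueous TFA at 0 °C, or Me2BBr at −78 °C) to the diol iodide F9, and acetylation returns to the route at 26.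

**Step 23.** Transmetalation of the hindered α-methyl alkenylstannane may be slow, which allows homocoupling and loss of the Z geometry over long reaction times. Fallback: starting from 25 and 29, the polarity is reversed. Boron–Takai olefination of 25 (Cl2CHBpin, CrCl2, LiI) gives the E vinylboronate F10, and Suzuki coupling of F10 with the iodide 29 (PdCl2(dppf), K3PO4, aqueous DMF, rt) gives 32 directly, without step 22.

## Further compounds

F1 | step 14 | C3 enol acetate of 17: 4-acetoxy-1-(dioxolanyl)-5,5-dimethoxypent-3-en-2-one type enone (olefin geometry not defined) | COC(OC)C(OC(C)=O)=CC(=O)[C@]1(C)OC(C)(C)O[C@@H]1[C@H](C=C)CO[Si](C)(C)C(C)(C)C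
F2 | step 14 | cyclobutyl acetate photoadduct (acetate of 18) | COC(OC)C1(OC(C)=O)C[C@H]2[C@H](CO[Si](C)(C)C(C)(C)C)[C@H]3OC(C)(C)O[C@@]3(C)C(=O)[C@@H]12
F3 | step 15 | C3 O-trimethylsilyl ketal of 20 | COC(OC)C1(O[Si](C)(C)C)C[C@@H]2CC(=O)[C@]3(C)OC(C)(C)O[C@@H]3[C@H]2CO1
F4 | step 15 | C5=C6 trimethylsilyl enol ether of F3 | COC(OC)C1(O[Si](C)(C)C)C[C@@H]2C=C(O[Si](C)(C)C)[C@]3(C)OC(C)(C)O[C@@H]3[C@H]2CO1
F5 | step 15 | C4a=C5 enone carrying the C3 silyl ketal | COC(OC)C1(O[Si](C)(C)C)CC2=CC(=O)[C@]3(C)OC(C)(C)O[C@@H]3[C@H]2CO1
F6 | step 7 | (Z)-tert-butyldimethyl{[4-(4,4,5,5-tetramethyl-1,3,2-dioxaborolan-2-yl)but-2-en-1-yl]oxy}silane | CC(C)(C)[Si](C)(C)OC/C=C\CB1OC(C)(C)C(C)(C)O1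
F7 | step 17 | (7R,8R,8aR)-7,8-(isopropylidenedioxy)-7-methyl-6-oxo-6,7,8,8a-tetrahydro-1H-isochromene-3-carbaldehyde | O=CC1=CC2=CC(=O)[C@]3(C)OC(C)(C)O[C@@H]3[C@H]2CO1
F8 | step 17 | (7R,8R,8aR)-3-[(E)-2-iodoethenyl]-7,8-(isopropylidenedioxy)-7-methyl-8,8a-dihydro-1H-isochromen-6(7H)-one | I/C=C/C1=CC2=CC(=O)[C@]3(C)OC(C)(C)O[C@@H]3[C@H]2CO1
F9 | step 17 | (7R,8R,8aR)-7,8-dihydroxy-3-[(E)-2-iodoethenyl]-7-methyl-8,8a-dihydro-1H-isochromen-6(7H)-one | I/C=C/C1=CC2=CC(=O)[C@](C)(O)[C@H](O)[C@H]2CO1
F10 | step 23 | (7R,8R,8aR)-7-hydroxy-7-methyl-6-oxo-3-[(E)-2-(4,4,5,5-tetramethyl-1,3,2-dioxaborolan-2-yl)ethenyl]-6,7,8,8a-tetrahydro-1H-isochromen-8-yl acetate | CC1(C)OB(/C=C/C2=CC3=CC(=O)[C@](C)(O)[C@H](OC(C)=O)[C@H]3CO2)OC1(C)C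
A1 | alternative 1 | pyran-4-ylidene 1,2-dione aldehyde (precursor of the ketyl cyclisation) | CC[C@H](C)/C=C(C)\C=C\C1=C\C(=C\C(=O)C(C)=O)[C@@H](C=O)CO1
A2 | alternative 1 | 7,8-diol (deacetyl target), product of the key step | CC[C@H](C)/C=C(C)\C=C\C1=CC2=CC(=O)[C@](C)(O)[C@H](O)[C@H]2CO1
A3 | alternative 2 | C8a iodide tethered to the ynone (C8a not defined) | CC[C@H](C)/C=C(C)\C=C\[C@@H](O[Si](C)(C)C(C)(C)C)CC#CC(=O)[C@]1(C)OC(C)(C)O[C@@H]1C(I)CO[Si](C)(C)C(C)(C)C
A4 | alternative 2 | ring B enone carrying the C4–C3 side arm, product of the key step | CC[C@H](C)/C=C(C)\C=C\[C@@H](O[Si](C)(C)C(C)(C)C)CC1=CC(=O)[C@]2(C)OC(C)(C)O[C@@H]2[C@H]1CO[Si](C)(C)C(C)(C)C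
A5 | alternative 3 | 4-methylene dihydropyran carrying the C6 dimethylamide | CC[C@H](C)/C=C(C)\C=C\C1=CC(=C)[C@H](CO1)[C@H]2OC(C)(C)O[C@@]2(C)C(=O)N(C)C
A6 | alternative 3 | 7,8-acetonide of the deacetyl target, product of the key step | CC[C@H](C)/C=C(C)\C=C\C1=CC2=CC(=O)[C@]3(C)OC(C)(C)O[C@@H]3[C@H]2CO1
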